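**The count.** Every nucleophile charged stands at any moment as free nucleophile, as target or as protonated nucleophile, and each target made sets one acid free.

| flask | electrophile | nucleophile | free base | remark | time |
|---|---|---|---|---|---|
| winter | 0.20 M | 0.95 equiv | 3 equiv | run made earlier |  |
| autumn | 0.20 M | 0.95 equiv | 1.5 equiv | run made earlier |  |
| spring | 0.20 M | 0.95 equiv | 6 equiv | run made earlier |  |
| ochre | 0.20 M | 0.950 equiv | 3.00 equiv | everything together in a closed stirred flask, run for 80 min | 80 min |
| blue | 0.20 M (fed, over 80.0 min) | 0.950 equiv | 3.00 equiv | a stirred flask in which electrophile is dosed at a steady rate over 80.0 min without added volume, worked up at 80 min | 80 min |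
| green | 0.20 M | 0.950 equiv | 3.00 equiv | a single well-mixed tank run continuously and read at steady state, 80 min in it on average |  |
| grey | 0.20 M | 0.950 equiv (fed, over 80.0 min) | 3.00 equiv | a stirred flask in which nucleophile is dosed at a steady rate over 80.0 min without added volume, worked up at 80 min | 80 min |

| run | time / min | target / % |
|---|---|---|
| winter | 6.00 | 8.0 |
| winter | 15.0 | 17.6 |
| winter | 20.0 | 21.3 |
| winter | 30.0 | 26.3 |
| winter | 40.0 | 31.4 |
| winter | 50.0 | 35.1 |
| autumn | 4.00 | 6.0 |
| autumn | 6.00 | 8.5 |
| autumn | 8.00 | 11.6 |
| autumn | 15.0 | 17.3 |
| autumn | 20.0 | 21.8 |
| autumn | 30.0 | 27.4 |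
| autumn | 50.0 | 33.8 |
| spring | 4.00 | 5.4 |
| spring | 6.00 | 8.6 |
| spring | 8.00 | 10.2 |
| spring | 15.0 | 17.0 |
| spring | 20.0 | 20.6 |
| spring | 30.0 | 27.2 |
| spring | 50.0 | 34.1 |

(scatter of a reading: 0.5 percentage points)

- the stated concentrations are those of everything mixed, before any reaction; amounts are the same in each set-up
- candidate steps: electrophile + nucleophile -> acid set free + target; nucleophile + acid set free <-> protonated nucleophile; acid set free + free base <-> salt of the base; acid set free -> by-product carried off; free base <-> dormant form; electrophile + acid set free -> side product
- the feed brings no volume worth counting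
- the earlier runs were made in a closed, stirred flask

- the set-up with the highest amount of target at the outlet or at the end, in percent of the electrophile put in ("none" if the first two lie within 2 percentage points) (ochre / blue / green / grey / none)
- amount of target at the outlet or at the end, in percent of the electrophile put in, ochre
- amount of target at the outlet or at the end, in percent of the electrophile put in, blue
- amount of target at the outlet or at the end, in percent of the electrophile put in, green
- amount of target at the outlet or at the end, in percent of the electrophile put in, grey

**Where acid goes.** At 50.0 min the readings give 33.8%, 35.1% and 34.1% for 1.5 equiv, 3 equiv and 6 equiv of free base, with a scatter of 0.5 percentage points. We therefore reckon that free base takes no visible acid in this time, and that each acid is held at once by a nucleophile. Each target then costs two nucleophiles, one built in and one protonated. Let x be the target as a fraction of the electrophile charged, and n the equivalents of nucleophile. Free nucleophile is then n − 2x, so on this count x stops at 47.5%, the acid ceiling h, which is half of n. The nucleophile is the limiting reagent.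

**One constant.** Take dx/dt = κ(1 − x)(n − 2x), with κ the rate constant times the electrophile charged. This integrates to x = h(E − 1)/(E − h), where E = exp[(2 − n)κt]. The mean of those readings, 34.3%, gives κ = 0.0164 min⁻¹.

**Two neighbours.** For ochre at 80 min we get 40.4%. Take a flask like ochre but with 3.80 equiv of nucleophile. Its ceiling is 190%, above the whole electrophile, so we get 95.3%. In this reckoning ochre comes out lower because its ceiling lies below the electrophile charged, so its free nucleophile shrinks as x nears h.

**Other vessels.** For green, the tank balance x = κτ(1 − x)(n − 2x) gives 30.7%. Blue and grey we read roughly as a closed flask at half the time, which gives 31.1%. We commit to ochre, ahead of both.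

**The result.** The forecast gave ochre, with 43%, 30%, 32.5% and 28% for ochre, blue, green and grey: “Batch wins clearly.” The flasks give ochre, with 40.7%, 30.1%, 30.9% and 28.2%.

    electrophile + nucleophile → acid set free + target (k = 0.00140 M⁻¹ s⁻¹)
    nucleophile + acid set free ⇌ protonated nucleophile, settled at all times (K = 20000 M⁻¹)
    acid set free + free base ⇌ salt of the base (K = 1700 M⁻¹, k = 0.00350 M⁻¹ s⁻¹)
    acid set free → by-product carried off (k = 2.70 × 10⁻⁴ s⁻¹)
    free base ⇌ dormant form (K = 0.500, k = 1.90 × 10⁻⁴ s⁻¹)
    electrophile + acid set free → side product (k = 0.00220 M⁻¹ s⁻¹)

**Not at rest.** The flask with 3.80 equiv of nucleophile gives 95.6%, and ochre stands below h at 80 min, but ochre is still moving. Left for 800 min, its target reaches 59.5%, past h, while its electrophile falls from 59.3% to 37.6% of the charge and its free nucleophile from 14.7% to 2.66% of its own charge. Over the same stretch its protonated nucleophile goes from 0.0807 M to 0.0660 M, and its salt of the base rises from 4.11 × 10⁻⁴ M to 0.0383 M.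

All runs were computed from invented constants; noise was put on by code.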